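| flask | left-handed substrate | right-handed substrate | gas | racemization catalyst | impurity | remark | time |
|---|---|---|---|---|---|---|---|
| zeta | 0.15 M | 0.15 M | 53 mM (held) | 0.46 mM | 0.39 mM | run made earlier |  |
| theta | 0.35 M | 0.35 M | 53 mM (held) | 0.46 mM | 0.39 mM | run made earlier |  |
| epsilon | 0.23 M | 0.23 M | 53 mM (held) | 0.46 mM | 0.78 mM | run made earlier |  |
| flask | 0.23 M | 0.23 M | 53 mM (held) | 0.46 mM | 0.39 mM |  | 2.5 min |

| run | time / s | left-handed product / % | right-handed product / % |
|---|---|---|---|
| zeta | 10.0 | 3.9 | 0.5 |
| zeta | 20.0 | 9.2 | 3.8 |
| zeta | 30.0 | 14.5 | 6.1 |
| zeta | 50.0 | 24.6 | 11.5 |
| zeta | 60.0 | 27.7 | 13.1 |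
| zeta | 90.0 | 38.0 | 21.1 |
| theta | 15.0 | 5.1 | 1.5 |
| theta | 30.0 | 7.8 | 3.2 |
| theta | 50.0 | 13.4 | 5.5 |
| theta | 60.0 | 15.5 | 5.8 |
| theta | 80.0 | 20.4 | 8.2 |
| theta | 90.0 | 23.4 | 10.5 |
| epsilon | 10.0 | 3.2 | 1.0 |
| epsilon | 15.0 | 4.4 | 2.5 |
| epsilon | 25.0 | 8.8 | 3.5 |
| epsilon | 50.0 | 17.3 | 8.9 |
| epsilon | 90.0 | 30.7 | 15.1 |

(readings scatter by 0.5 percentage points)

- coupling partner is single-handed; left-handed substrate and right-handed substrate are mirror images of each other, charged as a racemate, each of them at the stated concentration
- at the start none of the gas is in solution
- an excess is the difference of the two amounts in percent of their sum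
- an excess is below zero if the other one leads
- the handed part of coupling partner does not stay in what it makes, so the products of the two hands are mirror images too

* left-handed product and right-handed product together, in percent of the left-handed substrate and right-handed substrate charged together, at 2.5 min
* excess of left-handed product over right-handed product in the product at 2.5 min
* whether the exchange between left-handed substrate and right-handed substrate keeps pace with the reaction: how far the product's excess at 2.5 min gets from its value without exchange to its value with instant exchange (above 80 % keeps pace, below 20 % hardly takes part, else lags behind)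

0.0700 mM was the number I started from: the free catalyst, meaning the racemization catalyst charged less the impurity charged, on my assumption that impurity takes catalyst fast and one for one. In the epsilon run impurity exceeded catalyst, so on that assumption it held none free and showed the plain race of the two hands. Its selectivity factor s is the ratio of the logarithms of what remains of each substrate. With equal charges, each remainder is one minus twice its product reading, and s came to 2.65.

For the yield I joined two stretches and took impurity as leaving the rate alone. Epsilon, with this flask's substrate, had made 0.211 M of product by 90.0 s. That left 0.249 M of substrate, less than the zeta charge of 0.300 M, but I let zeta stand in for the rest: it made 0.122 M in 60.0 s, which completes 2.5 min. Together that is 72.4 % of the flask's charge.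

I then tried a right-handed remainder of 44.4 % of its charge. Through s this gives a left-handed remainder of 11.7 %, and their mean of 28.0 % matches the 27.6 % unreacted. The excess without exchange is therefore 22.8 %, while instant exchange holds it at s less one over s plus one, 45.2 %.

The weak link was treating 0.0700 mM as nothing. Zeta has that same free catalyst, yet its s read 2.60. One scatter on its excess, 1.2 percentage points, is 5.36 % of the gap between my two excesses, well under 20 %. So I committed to 72.4 %, an excess near 22.8 %, and exchange hardly taking part.

The forecast gave 72 %, 24 % and hardly takes part, holding that “exchange is already nearly dead”.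

The flask gives 71.6 % and 23.8 %, and exchange hardly takes part, at 4.4 % of the way.

    gas ⇌ coupling partner, rate k1*(csat - [coupling partner]) (kL = 0.0573 /s)
    racemization catalyst + impurity → spent catalyst (k = 5140 /M/s)
    coupling partner + left-handed substrate → left-handed product (k = 1.14 /M/s)
    left-handed substrate + racemization catalyst ⇌ right-handed substrate + racemization catalyst, rate k4*[racemization catalyst]*[left-handed substrate] forward; the back reaction follows from the equilibrium constant (k = 6.50 /M/s)
    coupling partner + right-handed substrate → right-handed product (k = 0.435 /M/s)

In the flask the racemization catalyst stood at 15.2 % of its charge, where the free catalyst's 15.2 % puts it. Part of why the flask's yield stood at 71.6 % was the hold-up of gas passing into coupling partner, together with the time given: the run without the hold-up reaches 98.5 %, and the run at ten times the time reaches 100 %.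

In the neighbour flask with 0.0018 M of catalyst, free catalyst comes to 1.41 mM, 78.3 % of its charge; computed, its catalyst stands at 78.3 % and its excess reaches 34.1 %.

The earlier runs and the new flask were computed for an exercise, and the scatter is random.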